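## Retrosynthetic overview

1. Target 26 ⇒ β-keto succinimide 23 (the maleimide C=C is restored last by selenoxide elimination) ⇒ aldol union of decalin aldehyde 17 with alkenyl succinimide 21.
2. 21 ⇒ heptanal + maleimide: an enamine-catalysed Michael addition sets the side-chain centre, and methylenation makes the vinyl group.
3. 17 ⇒ ketol 11: the C8 methyl comes from a C8 ketone (methylenation, hydroxyl-directed hydrogenation) and the C6 acid from a malonate (dealkoxycarbonylation, equilibration).
4. 11 ⇒ achiral trienone 9 by a catalytic enantioselective intramolecular dienolate Diels–Alder reaction; rings A and B form together in this one step, with C1, C2, C4a, C8a and the C4a hydroxyl.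
5. 9 ⇒ dimethyl malonate + chloroketone 3 + chloro-phosphorane 5 + glyoxal monoacetal 6. The imide ring is carried intact from maleimide.

Assumption: decalin positions are numbered as in the target (C1 acyl-bearing carbon, C2 methyl, C3=C4, C4a hydroxyl, C6 carboxyl, C8 methyl, C8a ring-fusion CH) and all descriptors refer to this numbering; the pseudo-enantiomer of the squaramide in step 5 is chosen so that 11 is formed, while the sense of induction of the organocatalyst in step 10 is a prediction and would be inverted, if needed, with the (R)-prolinol ether.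

## Route

Step 1
Reactants: 1 (E)-pent-3-enoic acid
Product: 2 (E)-N-methoxy-N-methylpent-3-enamide
Conditions: CDI, CH2Cl2, rt; then MeNH(OMe)·HCl, rt
Reagents that add atoms: N,O-dimethylhydroxylamine hydrochloride, CNOC.Cl
Why: Amide coupling through the acyl imidazole gives the Weinreb amide under conditions mild enough to keep the double bond in the β,γ position.

Step 2
Reactants: 2 (E)-N-methoxy-N-methylpent-3-enamide
Product: 3 (E)-1-chlorohex-4-en-2-one
Conditions: ICH2Cl, MeLi·LiBr, THF, −78 °C; then 1 M HCl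
Reagents that add atoms: chloroiodomethane, ClCI
Why: Carbenoid homologation of a Weinreb amide: chloromethyllithium made in situ adds once because the chelated tetrahedral adduct survives until the quench, giving the α-chloroketone.

Step 3
Reactants: 4 dimethyl malonate (3 equiv); 5 1-chloro-3-(triphenyl-λ5-phosphanylidene)propan-2-one; 6 2,2-dimethoxyacetaldehyde
Product: 8 dimethyl 2-[(3E)-5,5-dimethoxy-2-oxopent-3-en-1-yl]propanedioate, via malonate phosphorane 7 (not isolated)
Conditions: NaH (1 equiv), NaI (cat.), THF, 0 → 60 °C; then 6 (60% aq.), 45 °C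
Reagents that add atoms: none
Why: Malonate C-alkylation (SN2) by the chloromethyl ketone phosphorane, then an E-selective Wittig olefination of the stabilized ylide with the glyoxal monoacetal in the same pot, installs the dienophile arm.

Step 4
Reactants: 8 dimethyl 2-[(3E)-5,5-dimethoxy-2-oxopent-3-en-1-yl]propanedioate; 3 (E)-1-chlorohex-4-en-2-one
Product: 9 dimethyl 2-[(3E)-5,5-dimethoxy-2-oxopent-3-en-1-yl]-2-[(4E)-2-oxohex-4-en-1-yl]propanedioate
Conditions: NaH (1.0 equiv), THF, 0 °C; then 3, NaI (cat.), 0 °C → rt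
Reagents that add atoms: none
Why: SN2 malonate alkylation: the malonate anion of 8 (Na+ counter-ion) displaces chloride from the activated α-chloroketone faster than it adds to an enone, creating the achiral quaternary carbon that carries both arms.

Step 5
Reactants: 9 dimethyl 2-[(3E)-5,5-dimethoxy-2-oxopent-3-en-1-yl]-2-[(4E)-2-oxohex-4-en-1-yl]propanedioate
Product: 11 dimethyl (1S,2R,4aR,8aR)-1-(dimethoxymethyl)-4a-hydroxy-2-methyl-8-oxo-1,2,4a,5,6,7,8,8a-octahydronaphthalene-6,6-dicarboxylate, via dienol 10 (not isolated)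
Conditions: 3,5-bis(trifluoromethyl)phenyl squaramide of 9-amino-9-deoxy-epi-quinine or 9-amino-9-deoxy-epi-quinidine (10 mol%; pseudo-enantiomer chosen for 1S,2R,4aR,8aR), toluene (0.02 M), rt
Reagents that add atoms: none
Why: Proposed new method: the quinuclidine of the bifunctional catalyst is proposed to remove the doubly activated C4–H of the β,γ-unsaturated ketone and hold the resulting (Z)-1-oxido-diene as a chiral ammonium ion pair while the squaramide N–H pair binds the enone carbonyl of the other arm, so that an anion-accelerated intramolecular Diels–Alder reaction (vinylogous Michael bond C2–C1 leading, aldol-type bond C4a–C8a closing) through the tether-carbonyl-endo transition state forms rings A and B together, sets C1, C2, C4a and C8a (cis fusion, C1 substituent trans to the C2 methyl) and leaves the C4a oxygen as the free tertiary alcohol after proton return, with no background reaction because the diene exists only as the catalyst-bound dienolate; the closest known reactions are the bifunctional cinchona-base-catalysed Diels–Alder reactions of 3-hydroxy-2-pyrones and anthrones, squaramide-catalysed additions of allyl ketone dienolates, and the thermal cis-selective intramolecular Diels–Alder reaction of deca-1,7,9-trien-3-ones.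

Step 6
Reactants: 11 dimethyl (1S,2R,4aR,8aR)-1-(dimethoxymethyl)-4a-hydroxy-2-methyl-8-oxo-1,2,4a,5,6,7,8,8a-octahydronaphthalene-6,6-dicarboxylate
Product: 12 dimethyl (1S,2R,4aR,8aS)-1-(dimethoxymethyl)-4a-hydroxy-2-methyl-8-methylidene-1,2,4a,5,6,7,8,8a-octahydronaphthalene-6,6-dicarboxylate
Conditions: Cp2TiMe2 (3 equiv), toluene, 65 °C, dark
Reagents that add atoms: bis(cyclopentadienyl)dimethyltitanium (Cp2TiMe2), C[Ti](C)(C1C=CC=C1)C1C=CC=C1
Why: Titanium-carbene (Petasis-type) methylenation is non-basic, so the ketone becomes the exocyclic alkene without epimerizing C8a or eliminating the β-hydroxyl, and the ketone reacts faster than the hindered methyl esters.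

Step 7
Reactants: 12 dimethyl (1S,2R,4aR,8aS)-1-(dimethoxymethyl)-4a-hydroxy-2-methyl-8-methylidene-1,2,4a,5,6,7,8,8a-octahydronaphthalene-6,6-dicarboxylate
Product: 13 dimethyl (1S,2R,4aR,8S,8aR)-1-(dimethoxymethyl)-4a-hydroxy-2,8-dimethyl-1,2,4a,5,6,7,8,8a-octahydronaphthalene-6,6-dicarboxylate
Conditions: [Ir(cod)(PCy3)(py)]PF6 (2.5 mol%), H2 (1 atm), CH2Cl2, 0 °C, stopped after one equivalent of H2
Reagents that add atoms: none
Why: Hydroxyl-directed homogeneous hydrogenation: the C4a hydroxyl (axial on ring B, homoallylic to the methylidene) and the syn ester guide H2 to C8 from their face, cis to H-8a, which puts the new methyl on the face opposite the hydroxyl and cis to the C8a–C1 bond (8S), while the ring alkene, to which the hydroxyl is pseudo-equatorial and which is flanked by C4a and C2, reacts more slowly.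

Step 8
Reactants: 13 dimethyl (1S,2R,4aR,8S,8aR)-1-(dimethoxymethyl)-4a-hydroxy-2,8-dimethyl-1,2,4a,5,6,7,8,8a-octahydronaphthalene-6,6-dicarboxylate
Product: 15 methyl (1S,2R,4aR,6R,8S,8aR)-1-(dimethoxymethyl)-4a-hydroxy-2,8-dimethyl-1,2,4a,5,6,7,8,8a-octahydronaphthalene-6-carboxylate, via monoester epimers 14 (not isolated)
Conditions: NaCl, H2O, DMSO, 150 °C; then NaOMe (0.5 equiv), MeOH, 50 °C
Reagents that add atoms: none
Why: Krapcho dealkoxycarbonylation removes one ester and methoxide equilibration then places the remaining ester equatorial on the ring B chair fixed by the equatorial C8 methyl, that is trans to the C4a hydroxyl and cis to the methyl (6R), any lactone of the 6-epimer being reopened by methoxide.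

Step 9
Reactants: 15 methyl (1S,2R,4aR,6R,8S,8aR)-1-(dimethoxymethyl)-4a-hydroxy-2,8-dimethyl-1,2,4a,5,6,7,8,8a-octahydronaphthalene-6-carboxylate
Product: 17 (1S,2R,4aR,6R,8S,8aR)-1-formyl-4a-hydroxy-2,8-dimethyl-1,2,4a,5,6,7,8,8a-octahydronaphthalene-6-carboxylic acid, via acetal acid 16 (not isolated)
Conditions: LiOH, THF/MeOH/H2O, rt; then AcOH/H2O 4:1, 40 °C
Reagents that add atoms: lithium hydroxide, [Li+].[OH-]; water, O
Why: Saponification followed by mild acid hydrolysis of the dimethyl acetal unmasks the acid and the aldehyde, and C1 stays in its more stable arrangement trans to both neighbours.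

Step 10
Reactants: 18 heptanal; 19 maleimide
Product: 20 (2R)-2-(2,5-dioxopyrrolidin-3-yl)heptanal
Conditions: (S)-α,α-diphenylprolinol trimethylsilyl ether (10 mol%), CHCl3, 4 °C; 18 added slowly, 1:1 with 19
Reagents that add atoms: none
Why: Enamine-catalysed Michael addition of an aldehyde to maleimide, an atom-economical 1:1 addition in which slow addition of the aldehyde suppresses its self-aldol so no excess is needed: the shielding group of the prolinol ether directs attack to one enamine face, fixing the aldehyde α-carbon as R (it becomes the S side-chain centre), while the ring centre is inconsequential.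

Step 11
Reactants: 20 (2R)-2-(2,5-dioxopyrrolidin-3-yl)heptanal
Product: 21 3-[(3S)-oct-1-en-3-yl]pyrrolidine-2,5-dione
Conditions: Ph3PCH3Br (2.5 equiv), KOtBu (2.4 equiv), THF, 0 °C; then 20, −78 → 0 °C
Reagents that add atoms: methyltriphenylphosphonium bromide, C[P+](c1ccccc1)(c1ccccc1)c1ccccc1.[Br-]
Why: Wittig methylenation at low temperature turns the aldehyde into the vinyl group before the α-centre can epimerize, the excess ylide covering the imide N–H.

Step 12
Reactants: 21 3-[(3S)-oct-1-en-3-yl]pyrrolidine-2,5-dione (4 equiv); 17 (1S,2R,4aR,6R,8S,8aR)-1-formyl-4a-hydroxy-2,8-dimethyl-1,2,4a,5,6,7,8,8a-octahydronaphthalene-6-carboxylic acid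
Product: 22 (1S,2R,4aR,6R,8S,8aR)-4a-hydroxy-1-{hydroxy[4-[(3S)-oct-1-en-3-yl]-2,5-dioxopyrrolidin-3-yl]methyl}-2,8-dimethyl-1,2,4a,5,6,7,8,8a-octahydronaphthalene-6-carboxylic acid
Conditions: LiN(iPr)2 (8 equiv), THF, −78 → −40 °C; then 17, −78 °C; AcOH quench
Reagents that add atoms: none
Why: Aldol addition: the N,C-dianion of 21, formed by kinetic deprotonation at the unsubstituted ring CH2, adds to the aldehyde of 17 (two equivalents are spent on its acid and hydroxyl), uniting the fragments through centres that are erased in the next two steps.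

Step 13
Reactants: 22 (1S,2R,4aR,6R,8S,8aR)-4a-hydroxy-1-{hydroxy[4-[(3S)-oct-1-en-3-yl]-2,5-dioxopyrrolidin-3-yl]methyl}-2,8-dimethyl-1,2,4a,5,6,7,8,8a-octahydronaphthalene-6-carboxylic acid
Product: 23 (1S,2R,4aR,6R,8S,8aR)-4a-hydroxy-2,8-dimethyl-1-{[4-[(3S)-oct-1-en-3-yl]-2,5-dioxopyrrolidin-3-yl]carbonyl}-1,2,4a,5,6,7,8,8a-octahydronaphthalene-6-carboxylic acid
Conditions: Dess–Martin periodinane (1.5 equiv), CH2Cl2, 0 °C → rt
Reagents that add atoms: none
Why: Dess–Martin oxidation converts the secondary carbinol into the ketone of a β-keto imide and leaves the tertiary alcohol, the acid and the alkenes alone.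

Step 14
Reactants: 23 (1S,2R,4aR,6R,8S,8aR)-4a-hydroxy-2,8-dimethyl-1-{[4-[(3S)-oct-1-en-3-yl]-2,5-dioxopyrrolidin-3-yl]carbonyl}-1,2,4a,5,6,7,8,8a-octahydronaphthalene-6-carboxylic acid
Product: 26 (1S,2R,4aR,6R,8S,8aR)-4a-hydroxy-2,8-dimethyl-1-{[4-[(3S)-oct-1-en-3-yl]-2,5-dioxo-2,5-dihydro-1H-pyrrol-3-yl]carbonyl}-1,2,4a,5,6,7,8,8a-octahydronaphthalene-6-carboxylic acid, via selenide 24 (not isolated), via selenoxide 25 (not isolated)
Conditions: N-(phenylseleno)phthalimide (1.2 equiv), CH2Cl2, rt; then H2O2 (30% aq.), pyridine, 0 °C → rt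
Reagents that add atoms: none
Why: α-Selenenylation of the enolized β-keto imide and selenoxide syn-elimination toward the only β-hydrogen form the maleimide C=C under near-neutral conditions that spare the doubly allylic side-chain centre.

## Compound list

1 | (E)-pent-3-enoic acid | C/C=C/CC(=O)O | starting material
2 | (E)-N-methoxy-N-methylpent-3-enamide | C/C=C/CC(=O)N(C)OC | intermediate
3 | (E)-1-chlorohex-4-en-2-one | C/C=C/CC(=O)CCl | intermediate
4 | dimethyl malonate | COC(=O)CC(=O)OC | starting material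
5 | 1-chloro-3-(triphenyl-λ5-phosphanylidene)propan-2-one | O=C(CCl)C=P(c1ccccc1)(c1ccccc1)c1ccccc1 | starting material
6 | 2,2-dimethoxyacetaldehyde | COC(OC)C=O | starting material
7 | dimethyl 2-[2-oxo-3-(triphenyl-λ5-phosphanylidene)propyl]propanedioate (not isolated) | COC(=O)C(CC(=O)C=P(c1ccccc1)(c1ccccc1)c1ccccc1)C(=O)OC | intermediate
8 | dimethyl 2-[(3E)-5,5-dimethoxy-2-oxopent-3-en-1-yl]propanedioate | COC(=O)C(CC(=O)/C=C/C(OC)OC)C(=O)OC | intermediate
9 | dimethyl 2-[(3E)-5,5-dimethoxy-2-oxopent-3-en-1-yl]-2-[(4E)-2-oxohex-4-en-1-yl]propanedioate (achiral trienone) | COC(=O)C(CC(=O)C/C=C/C)(CC(=O)/C=C/C(OC)OC)C(=O)OC | intermediate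
10 | dimethyl 2-[(3E)-5,5-dimethoxy-2-oxopent-3-en-1-yl]-2-[(2Z,4E)-2-hydroxyhexa-2,4-dien-1-yl]propanedioate (dienol, present as its catalyst-bound dienolate, not isolated) | COC(=O)C(C/C(O)=C/C=C/C)(CC(=O)/C=C/C(OC)OC)C(=O)OC | intermediate
11 | dimethyl (1S,2R,4aR,8aR)-1-(dimethoxymethyl)-4a-hydroxy-2-methyl-8-oxo-1,2,4a,5,6,7,8,8a-octahydronaphthalene-6,6-dicarboxylate (cis-fused; 4a-OH, 8a-H and the C1 substituent on one face, 2-methyl on the other) | COC(OC)[C@@H]1[C@H]2C(=O)CC(C(=O)OC)(C(=O)OC)C[C@@]2(O)C=C[C@H]1C | intermediate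
12 | dimethyl (1S,2R,4aR,8aS)-1-(dimethoxymethyl)-4a-hydroxy-2-methyl-8-methylidene-1,2,4a,5,6,7,8,8a-octahydronaphthalene-6,6-dicarboxylate | COC(OC)[C@@H]1[C@H]2C(=C)CC(C(=O)OC)(C(=O)OC)C[C@@]2(O)C=C[C@H]1C | intermediate
13 | dimethyl (1S,2R,4aR,8S,8aR)-1-(dimethoxymethyl)-4a-hydroxy-2,8-dimethyl-1,2,4a,5,6,7,8,8a-octahydronaphthalene-6,6-dicarboxylate | COC(OC)[C@@H]1[C@H]2[C@@H](C)CC(C(=O)OC)(C(=O)OC)C[C@@]2(O)C=C[C@H]1C | intermediate
14 | methyl (1S,2R,4aR,8S,8aR)-1-(dimethoxymethyl)-4a-hydroxy-2,8-dimethyl-1,2,4a,5,6,7,8,8a-octahydronaphthalene-6-carboxylate, mixture of C6 epimers (not isolated) | COC(OC)[C@@H]1[C@H]2[C@@H](C)CC(C(=O)OC)C[C@@]2(O)C=C[C@H]1C | intermediate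
15 | methyl (1S,2R,4aR,6R,8S,8aR)-1-(dimethoxymethyl)-4a-hydroxy-2,8-dimethyl-1,2,4a,5,6,7,8,8a-octahydronaphthalene-6-carboxylate | COC(OC)[C@@H]1[C@H]2[C@@H](C)C[C@@H](C(=O)OC)C[C@@]2(O)C=C[C@H]1C | intermediate
16 | (1S,2R,4aR,6R,8S,8aR)-1-(dimethoxymethyl)-4a-hydroxy-2,8-dimethyl-1,2,4a,5,6,7,8,8a-octahydronaphthalene-6-carboxylic acid (as its lithium salt in the flask, not isolated) | COC(OC)[C@@H]1[C@H]2[C@@H](C)C[C@@H](C(=O)O)C[C@@]2(O)C=C[C@H]1C | intermediate
17 | (1S,2R,4aR,6R,8S,8aR)-1-formyl-4a-hydroxy-2,8-dimethyl-1,2,4a,5,6,7,8,8a-octahydronaphthalene-6-carboxylic acid | O=C[C@@H]1[C@H]2[C@@H](C)C[C@@H](C(=O)O)C[C@@]2(O)C=C[C@H]1C | intermediate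
18 | heptanal | CCCCCCC=O | starting material
19 | maleimide (1H-pyrrole-2,5-dione) | O=C1C=CC(=O)N1 | starting material
20 | (2R)-2-(2,5-dioxopyrrolidin-3-yl)heptanal (ring carbon unassigned, inconsequential) | O=C[C@H](CCCCC)C1CC(=O)NC1=O | intermediate
21 | 3-[(3S)-oct-1-en-3-yl]pyrrolidine-2,5-dione (ring carbon unassigned, inconsequential) | C=C[C@H](CCCCC)C1CC(=O)NC1=O | intermediate
22 | (1S,2R,4aR,6R,8S,8aR)-4a-hydroxy-1-{hydroxy[4-[(3S)-oct-1-en-3-yl]-2,5-dioxopyrrolidin-3-yl]methyl}-2,8-dimethyl-1,2,4a,5,6,7,8,8a-octahydronaphthalene-6-carboxylic acid (carbinol and imide ring carbons as a mixture) | C=C[C@H](CCCCC)C1C(C(O)[C@@H]2[C@H]3[C@@H](C)C[C@@H](C(=O)O)C[C@@]3(O)C=C[C@H]2C)C(=O)NC1=O | intermediate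
23 | (1S,2R,4aR,6R,8S,8aR)-4a-hydroxy-2,8-dimethyl-1-{[4-[(3S)-oct-1-en-3-yl]-2,5-dioxopyrrolidin-3-yl]carbonyl}-1,2,4a,5,6,7,8,8a-octahydronaphthalene-6-carboxylic acid (imide ring carbons as a mixture) | C=C[C@H](CCCCC)C1C(C(=O)[C@@H]2[C@H]3[C@@H](C)C[C@@H](C(=O)O)C[C@@]3(O)C=C[C@H]2C)C(=O)NC1=O | intermediate
24 | 3-(phenylselanyl) derivative of 23 at the acyl-bearing imide ring carbon (not isolated) | C=C[C@H](CCCCC)C1C([Se]c2ccccc2)(C(=O)[C@@H]3[C@H]4[C@@H](C)C[C@@H](C(=O)O)C[C@@]4(O)C=C[C@H]3C)C(=O)NC1=O | intermediate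
25 | selenoxide of 24 (not isolated) | C=C[C@H](CCCCC)C1C([Se](=O)c2ccccc2)(C(=O)[C@@H]3[C@H]4[C@@H](C)C[C@@H](C(=O)O)C[C@@]4(O)C=C[C@H]3C)C(=O)NC1=O | intermediate
26 | (1S,2R,4aR,6R,8S,8aR)-4a-hydroxy-2,8-dimethyl-1-{[4-[(3S)-oct-1-en-3-yl]-2,5-dioxo-2,5-dihydro-1H-pyrrol-3-yl]carbonyl}-1,2,4a,5,6,7,8,8a-octahydronaphthalene-6-carboxylic acid (CNP0326775.3) | C=C[C@H](CCCCC)C1=C(C(=O)[C@@H]2[C@H]3[C@@H](C)C[C@@H](C(=O)O)C[C@@]3(O)C=C[C@H]2C)C(=O)NC1=O | target

## Step count and risks

Total: 14 steps. Longest linear sequence: 11 steps (1, 2, 4, 5, 6, 7, 8, 9, 12, 13, 14).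

**Step 5 (proposed new reaction).** The dienolate may instead add through its α-carbon to the C8 ketone (a reversible six-ring aldol of the 1,5-diketone), the β,γ-enone may drift into conjugation, and cis/trans fusion and enantioselectivity are untested. The fallback uses known chemistry and sets out from 9. Soft enolisation (iPr3SiOTf, Et3N, CH2Cl2, −78 °C) gives the triisopropylsilyl dienol ether F1. This is cyclised at −78 °C with the protonated (S)-o-tolyl oxazaborolidine (Tf2NH-activated), an established catalyst class for enantioselective Diels–Alder reactions of enones with silyloxy dienes, to the silyl ether F2. HF·pyridine then removes the silyl group and the route is rejoined at 11.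

**Step 7 (directed hydrogenation).** The ring alkene may also be reduced, or hydrogen may arrive from the wrong face. The fallback sets out from 12 and changes both order and mechanism. Dealkoxycarbonylation first (NaCl, H2O, DMSO, 150 °C) gives the methylidene monoester F3. A radical hydrogen-atom-transfer hydrogenation (Mn(dpm)3, dpm = 2,2,6,6-tetramethylheptane-3,5-dionate, with PhSiH3 and tBuOOH in iPrOH) then reduces only the 1,1-disubstituted alkene. Axial hydrogen delivery from the convex face should give the equatorial C8 methyl. The route is rejoined at 14, which is equilibrated with NaOMe as in step 8.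

**Step 12 (fragment union).** Dianion formation from the N–H succinimide and its aldol with an unprotected hydroxy acid may be inefficient. The fallback sets out from 21. Selenenylation (LiN(iPr)2, then PhSeBr) gives the selenide F4, and oxidation with H2O2 with syn-elimination gives the 3-alkylmaleimide F5. A thiazolium-catalysed Stetter reaction (3-benzyl-5-(2-hydroxyethyl)-4-methylthiazolium chloride, Et3N, dioxane, 60 °C) adds the acyl anion of aldehyde 17 to the unsubstituted carbon of F5. This rejoins the route at 23 without the aldol and oxidation steps.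

## Further compounds

F1 | step 5 | dimethyl 2-[(3E)-5,5-dimethoxy-2-oxopent-3-en-1-yl]-2-[(2Z,4E)-2-[(triisopropylsilyl)oxy]hexa-2,4-dien-1-yl]propanedioate | COC(=O)C(C/C(O[Si](C(C)C)(C(C)C)C(C)C)=C/C=C/C)(CC(=O)/C=C/C(OC)OC)C(=O)OC
F2 | step 5 | dimethyl (1S,2R,4aR,8aR)-1-(dimethoxymethyl)-2-methyl-8-oxo-4a-[(triisopropylsilyl)oxy]-1,2,4a,5,6,7,8,8a-octahydronaphthalene-6,6-dicarboxylate | COC(OC)[C@@H]1[C@H]2C(=O)CC(C(=O)OC)(C(=O)OC)C[C@@]2(O[Si](C(C)C)(C(C)C)C(C)C)C=C[C@H]1C
F3 | step 7 | methyl (1S,2R,4aR,8aS)-1-(dimethoxymethyl)-4a-hydroxy-2-methyl-8-methylidene-1,2,4a,5,6,7,8,8a-octahydronaphthalene-6-carboxylate, mixture of C6 epimers | COC(OC)[C@@H]1[C@H]2C(=C)CC(C(=O)OC)C[C@@]2(O)C=C[C@H]1C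
F4 | step 12 | 3-[(3S)-oct-1-en-3-yl]-4-(phenylselanyl)pyrrolidine-2,5-dione | C=C[C@H](CCCCC)C1C([Se]c2ccccc2)C(=O)NC1=O
F5 | step 12 | 3-[(3S)-oct-1-en-3-yl]-1H-pyrrole-2,5-dione | C=C[C@H](CCCCC)C1=CC(=O)NC1=O
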